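The ring is numbered C1 (methyl-bearing oxirane carbon), C2 (ketone), C3 (acetoxy carbon), C4 (side-chain carbon), C5 (carbinol), C6 (oxirane CH). The plan cuts C3–C4 and C5–C6. It exploits that C3 and C5 are both oxygenated carbons flanking C4, so C4–C5 can come from an enolisable aldehyde, and that C6 lies β to the C2 carbonyl of the cyclohexane, so a temporary nitro group can reverse its polarity. A proline-mediated aldol/Henry domino of enal 11 with γ-nitro aldehyde 3 closes the carbocycle and sets C3, C4 and C5 in one operation; nitrite loss then gives the C1=C6 enone for the epoxide.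

Key step: step 6

Assumption: compounds 1, 2, 4, 5, 7 and 9 are purchased; 1 and 4 are catalogue items of limited shelf life and are distilled before use.

Step 1
Reactants: 1 (E)-1-nitroprop-1-ene; 2 2-[(tert-butyldimethylsilyl)oxy]acetaldehyde
Product: 3 (2S,3S)-2-[(tert-butyldimethylsilyl)oxy]-3-methyl-4-nitrobutanal
Conditions: 1-[(1R,2R)-2-aminocyclohexyl]-3-[3,5-bis(trifluoromethyl)phenyl]thiourea (15 mol %), CH2Cl2, rt
Reagents that add atoms: none
Why: Primary-amine–thiourea-catalysed anti-selective Michael addition, in which the hydrogen-bonded Z-enamine of 2 adds to the thiourea-bound nitroalkene and should set both new centres (the later C2 and C1) in the anti 2S,3S sense under catalyst control, the enantiomeric catalyst being the remedy if the sense of induction proves opposite.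

Step 2
Reactants: 4 (2E)-4,4-dimethoxy-2-methylbut-2-enal; 5 allyltributylstannane
Product: 6 (2E,4S)-1,1-dimethoxy-3-methylhepta-2,6-dien-4-ol
Conditions: (S)-BINOL (10 mol %), Ti(OiPr)4 (10 mol %), 4 Å MS, CH2Cl2, −20 °C
Reagents that add atoms: none
Why: Keck asymmetric allylation, in which the BINOL–titanium Lewis acid activates the enal and the stannane adds 1,2 to one carbonyl face, which for alkenyl aldehydes with the S ligand should give the 4S carbinol (the later side-chain carbinol C8) and leaves the acetal untouched.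

Step 3
Reactants: 6 (2E,4S)-1,1-dimethoxy-3-methylhepta-2,6-dien-4-ol; 7 angelic acid, (2Z)-2-methylbut-2-enoic acid
Product: 8 (2E,4S)-1,1-dimethoxy-3-methylhepta-2,6-dien-4-yl (2Z)-2-methylbut-2-enoate
Conditions: 7, 2,4,6-Cl3C6H2COCl, Et3N, toluene, rt; then 6, 80 °C
Reagents that add atoms: none
Why: Yamaguchi-type esterification through the mixed 2,4,6-trichlorobenzoic anhydride of 7, run without DMAP so that the Z (angelate) geometry should not drift to the tiglate and the carbinol centre is not touched.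

Step 4
Reactants: 8 (2E,4S)-1,1-dimethoxy-3-methylhepta-2,6-dien-4-yl (2Z)-2-methylbut-2-enoate; 9 2-methylbut-2-ene
Product: 10 (2E,4S)-1,1-dimethoxy-3,7-dimethylocta-2,6-dien-4-yl (2Z)-2-methylbut-2-enoate
Conditions: second-generation Grubbs catalyst RuCl2(=CHPh)(PCy3)(H2IMes) (5 mol %), 9 (excess), CH2Cl2, 40 °C
Reagents that add atoms: none
Why: Olefin cross-metathesis with excess 2-methylbut-2-ene, which should convert only the monosubstituted terminal alkene into the prenyl alkene because the trisubstituted acetal alkene and the angelate alkene are too hindered and too electron-poor to enter the catalytic cycle.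

Step 5
Reactants: 10 (2E,4S)-1,1-dimethoxy-3,7-dimethylocta-2,6-dien-4-yl (2Z)-2-methylbut-2-enoate
Product: 11 (2E,4S)-3,7-dimethyl-1-oxoocta-2,6-dien-4-yl (2Z)-2-methylbut-2-enoate
Conditions: Amberlyst-15 (cat.), acetone/H2O, rt
Reagents that add atoms: water, O
Why: Acid-catalysed acetal hydrolysis, which is favoured because it releases a conjugated enal and should spare the allylic angelate under these mild heterogeneous conditions.

Step 6
Reactants: 3 (2S,3S)-2-[(tert-butyldimethylsilyl)oxy]-3-methyl-4-nitrobutanal; 11 (2E,4S)-3,7-dimethyl-1-oxoocta-2,6-dien-4-yl (2Z)-2-methylbut-2-enoate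
Product: 13 (3S)-2-[(1S,2S,3S,4S,5S,6R)-5-{[tert-butyl(dimethyl)silyl]oxy}-2,6-dihydroxy-4-methyl-3-nitrocyclohexyl]-6-methylhepta-1,5-dien-3-yl (2Z)-2-methylbut-2-enoate, via aldol adduct 12 (not isolated)
Conditions: L-proline (30 mol %), DMF, 4 °C to rt, slow addition of 11 (1.5 equiv); then Et3N (0.5 equiv), rt, same flask
Reagents that add atoms: none
Why: Proposed new method: proline and enal 11 form a dienamine whose α-carbon (C4) adds to the aldehyde carbon (C3) of 3 through the hydrogen-bonded enamine aldol transition state, which forms C3–C4, leaves the exocyclic methylene of the side chain and frees the C5 aldehyde, and the C6 nitronate then closes onto that aldehyde in an intramolecular Henry reaction, which forms C5–C6. The closest known reactions are the proline-catalysed cross-aldol of aldehydes with α-silyloxy aldehyde acceptors, the α-functionalisation of enals through dienamines and the Henry cyclisation of 6-nitro aldehydes to nitrocyclohexanols (as in amine-mediated Michael/Henry dominos); their combination on these two partners is what is new. The one ring that closes, the carbocycle, does so in a 6-(enolexo)-exo-trig mode. C3 is set by L-proline, whose preferred aldehyde face coincides with the Felkin–Anh face beside the C2 silyloxy centre (matched pair), while C4, C5 and C6 are set under thermodynamic control, since the α-formyl centre epimerises through the enamine and the Henry closure is reversible, so that the chair with equatorial methyl, hydroxyl, side-chain and nitro groups and only the C2 silyloxy group axial should accumulate. The step needs α- rather than γ-attack of the dienamine and cross- rather than self-aldolisation; the first is secured by the carboxylic-acid-directed transition state that only the α-carbon can reach, the second by the α-branched, poorly enolisable acceptor 3 and the slow addition of 11, whose β,β-disubstituted iminium is also a poor Michael acceptor for the nitronate.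

Step 7
Reactants: 13 (3S)-2-[(1S,2S,3S,4S,5S,6R)-5-{[tert-butyl(dimethyl)silyl]oxy}-2,6-dihydroxy-4-methyl-3-nitrocyclohexyl]-6-methylhepta-1,5-dien-3-yl (2Z)-2-methylbut-2-enoate
Product: 14 (3S)-2-[(1S,2S,3S,4S,5S,6R)-2,5,6-trihydroxy-4-methyl-3-nitrocyclohexyl]-6-methylhepta-1,5-dien-3-yl (2Z)-2-methylbut-2-enoate
Conditions: HF·pyridine, THF, 0 °C to rt
Reagents that add atoms: none
Why: Fluoride-driven cleavage of the hindered axial silyl ether under acidic, non-basic conditions, which should leave the base-labile β-nitro alcohol (no retro-Henry), both esters and all stereocentres untouched.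

Step 8
Reactants: 14 (3S)-2-[(1S,2S,3S,4S,5S,6R)-2,5,6-trihydroxy-4-methyl-3-nitrocyclohexyl]-6-methylhepta-1,5-dien-3-yl (2Z)-2-methylbut-2-enoate
Product: 17 (3S)-2-[(1R,2S,3S,4S,5S,6R)-2-{[tert-butyl(dimethyl)silyl]oxy}-5,6-dihydroxy-4-methyl-3-nitrocyclohexyl]-6-methylhepta-1,5-dien-3-yl (2Z)-2-methylbut-2-enoate, via phenylboronate 15 (not isolated), via silylated phenylboronate 16 (not isolated)
Conditions: PhB(OH)2 (1.05 equiv), 4 Å MS, CH2Cl2, rt; TBSOTf, 2,6-lutidine, −78 °C; then pinacol, MeOH, rt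
Reagents that add atoms: tert-butyldimethylsilyl trifluoromethanesulfonate, CC(C)(C)[Si](C)(C)OS(=O)(=O)C(F)(F)F
Why: Transient cyclic boronate protection of the cis C2/C3 diol (the diequatorial C3/C5 pair cannot chelate boron) leaves only the C5 hydroxyl to be silylated, after which transesterification with pinacol frees the diol, so that site-selectivity rests on ring geometry and not on relative rates.

Step 9
Reactants: 17 (3S)-2-[(1R,2S,3S,4S,5S,6R)-2-{[tert-butyl(dimethyl)silyl]oxy}-5,6-dihydroxy-4-methyl-3-nitrocyclohexyl]-6-methylhepta-1,5-dien-3-yl (2Z)-2-methylbut-2-enoate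
Product: 18 (3S)-2-[(1R,2S,3S,4S,5S,6R)-6-(acetyloxy)-2-{[tert-butyl(dimethyl)silyl]oxy}-5-hydroxy-4-methyl-3-nitrocyclohexyl]-6-methylhepta-1,5-dien-3-yl (2Z)-2-methylbut-2-enoate
Conditions: 2-aminoethyl diphenylborinate Ph2BOCH2CH2NH2 (10 mol %), AcCl (1.1 equiv), i-Pr2NEt, MeCN, 0 °C
Reagents that add atoms: acetyl chloride, CC(Cl)=O
Why: Borinic-acid-catalysed regioselective acylation of a cis-1,2-diol, in which the tetracoordinate borinate formed across the axial C2 and equatorial C3 hydroxyls should be acetylated at the more nucleophilic equatorial C3 oxygen.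

Step 10
Reactants: 18 (3S)-2-[(1R,2S,3S,4S,5S,6R)-6-(acetyloxy)-2-{[tert-butyl(dimethyl)silyl]oxy}-5-hydroxy-4-methyl-3-nitrocyclohexyl]-6-methylhepta-1,5-dien-3-yl (2Z)-2-methylbut-2-enoate
Product: 20 (3S)-2-[(1R,2R,6R)-6-(acetyloxy)-2-{[tert-butyl(dimethyl)silyl]oxy}-4-methyl-5-oxocyclohex-3-en-1-yl]-6-methylhepta-1,5-dien-3-yl (2Z)-2-methylbut-2-enoate, via nitro ketone 19 (not isolated)
Conditions: Dess–Martin periodinane, CH2Cl2, rt; then Et3N, 0 °C, same flask
Reagents that add atoms: none
Why: Dess–Martin oxidation of the only free (C2) hydroxyl gives the β-nitro ketone, from which triethylamine should expel nitrite by an E1cB elimination through the C1 enolate, so that the conjugated C1=C6 enone forms while the equatorial, thermodynamically preferred C3 acetoxy centre is kept.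

Step 11
Reactants: 20 (3S)-2-[(1R,2R,6R)-6-(acetyloxy)-2-{[tert-butyl(dimethyl)silyl]oxy}-4-methyl-5-oxocyclohex-3-en-1-yl]-6-methylhepta-1,5-dien-3-yl (2Z)-2-methylbut-2-enoate
Product: 21 (3S)-2-[(1R,2S,3R,4R,6R)-4-(acetyloxy)-2-{[tert-butyl(dimethyl)silyl]oxy}-6-methyl-5-oxo-7-oxabicyclo[4.1.0]heptan-3-yl]-6-methylhepta-1,5-dien-3-yl (2Z)-2-methylbut-2-enoate
Conditions: t-BuOOH (in decane), DBU, CH2Cl2, 0 °C
Reagents that add atoms: tert-butyl hydroperoxide, CC(C)(C)OO
Why: Weitz–Scheffer nucleophilic epoxidation, in which the tert-butyl peroxide anion adds to C6 of the enone on the face opposite the adjacent bulky C5 silyloxy group and the enolate closes the oxirane, which should set C1 and C6 trans to the C5 oxygen while the isolated alkenes and the angelate do not react.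

Step 12
Reactants: 21 (3S)-2-[(1R,2S,3R,4R,6R)-4-(acetyloxy)-2-{[tert-butyl(dimethyl)silyl]oxy}-6-methyl-5-oxo-7-oxabicyclo[4.1.0]heptan-3-yl]-6-methylhepta-1,5-dien-3-yl (2Z)-2-methylbut-2-enoate
Product: 22 (3S)-2-[(1R,2S,3S,4R,6R)-4-(acetyloxy)-2-hydroxy-6-methyl-5-oxo-7-oxabicyclo[4.1.0]heptan-3-yl]-6-methylhepta-1,5-dien-3-yl (2Z)-2-methylbut-2-enoate
Conditions: HF·pyridine, pyridine, THF, 0 °C to rt
Reagents that add atoms: none
Why: Fluoride-mediated desilylation with buffered HF·pyridine, chosen because these weakly acidic conditions should avoid acetyl migration, retro-aldol cleavage and opening of the electron-poor keto-epoxide.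

Compound list
1 | (E)-1-nitroprop-1-ene | C/C=C/[N+](=O)[O-] | starting material
2 | 2-[(tert-butyldimethylsilyl)oxy]acetaldehyde | O=CCO[Si](C)(C)C(C)(C)C | starting material
3 | (2S,3S)-2-[(tert-butyldimethylsilyl)oxy]-3-methyl-4-nitrobutanal | O=C[C@@H](O[Si](C)(C)C(C)(C)C)[C@@H](C)C[N+](=O)[O-] | intermediate
4 | (2E)-4,4-dimethoxy-2-methylbut-2-enal | O=C/C(C)=C/C(OC)OC | starting material
5 | allyltributylstannane | C=CC[Sn](CCCC)(CCCC)CCCC | starting material
6 | (2E,4S)-1,1-dimethoxy-3-methylhepta-2,6-dien-4-ol | COC(OC)/C=C(\C)[C@@H](O)CC=C | intermediate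
7 | angelic acid, (2Z)-2-methylbut-2-enoic acid | C/C=C(/C)C(=O)O | starting material
8 | (2E,4S)-1,1-dimethoxy-3-methylhepta-2,6-dien-4-yl (2Z)-2-methylbut-2-enoate | COC(OC)/C=C(\C)[C@H](CC=C)OC(=O)/C(C)=C\C | intermediate
9 | 2-methylbut-2-ene | CC=C(C)C | starting material
10 | (2E,4S)-1,1-dimethoxy-3,7-dimethylocta-2,6-dien-4-yl (2Z)-2-methylbut-2-enoate | COC(OC)/C=C(\C)[C@H](CC=C(C)C)OC(=O)/C(C)=C\C | intermediate
11 | (2E,4S)-3,7-dimethyl-1-oxoocta-2,6-dien-4-yl (2Z)-2-methylbut-2-enoate | O=C/C=C(\C)[C@H](CC=C(C)C)OC(=O)/C(C)=C\C | intermediate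
12 | aldol adduct, (3S)-2-[(2R,3R,4S,5S)-4-{[tert-butyl(dimethyl)silyl]oxy}-3-hydroxy-5-methyl-6-nitro-1-oxohexan-2-yl]-6-methylhepta-1,5-dien-3-yl (2Z)-2-methylbut-2-enoate (the C4 epimer that cyclises) | O=C[C@@H]([C@@H](O)[C@@H](O[Si](C)(C)C(C)(C)C)[C@@H](C)C[N+](=O)[O-])C(=C)[C@H](CC=C(C)C)OC(=O)/C(C)=C\C | intermediate
13 | (3S)-2-[(1S,2S,3S,4S,5S,6R)-5-{[tert-butyl(dimethyl)silyl]oxy}-2,6-dihydroxy-4-methyl-3-nitrocyclohexyl]-6-methylhepta-1,5-dien-3-yl (2Z)-2-methylbut-2-enoate (chair: only the silyloxy group axial) | C=C([C@H]1[C@H](O)[C@@H]([N+](=O)[O-])[C@H](C)[C@H](O[Si](C)(C)C(C)(C)C)[C@@H]1O)[C@H](CC=C(C)C)OC(=O)/C(C)=C\C | intermediate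
14 | (3S)-2-[(1S,2S,3S,4S,5S,6R)-2,5,6-trihydroxy-4-methyl-3-nitrocyclohexyl]-6-methylhepta-1,5-dien-3-yl (2Z)-2-methylbut-2-enoate | C=C([C@H]1[C@H](O)[C@@H]([N+](=O)[O-])[C@H](C)[C@H](O)[C@@H]1O)[C@H](CC=C(C)C)OC(=O)/C(C)=C\C | intermediate
15 | cyclic phenylboronate of 14 across the cis C2 and C3 oxygens (cis-fused 2-phenyl-1,3,2-dioxaborolane, C5 hydroxyl free, configuration as in 14) | C=C([C@H]1[C@H](O)[C@@H]([N+](=O)[O-])[C@H](C)[C@@H]3OB(c4ccccc4)O[C@H]13)[C@H](CC=C(C)C)OC(=O)/C(C)=C\C | intermediate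
16 | C5 tert-butyldimethylsilyl ether of phenylboronate 15 | C=C([C@H]1[C@H](O[Si](C)(C)C(C)(C)C)[C@@H]([N+](=O)[O-])[C@H](C)[C@@H]3OB(c4ccccc4)O[C@H]13)[C@H](CC=C(C)C)OC(=O)/C(C)=C\C | intermediate
17 | (3S)-2-[(1R,2S,3S,4S,5S,6R)-2-{[tert-butyl(dimethyl)silyl]oxy}-5,6-dihydroxy-4-methyl-3-nitrocyclohexyl]-6-methylhepta-1,5-dien-3-yl (2Z)-2-methylbut-2-enoate | C=C([C@H]1[C@H](O[Si](C)(C)C(C)(C)C)[C@@H]([N+](=O)[O-])[C@H](C)[C@H](O)[C@@H]1O)[C@H](CC=C(C)C)OC(=O)/C(C)=C\C | intermediate
18 | (3S)-2-[(1R,2S,3S,4S,5S,6R)-6-(acetyloxy)-2-{[tert-butyl(dimethyl)silyl]oxy}-5-hydroxy-4-methyl-3-nitrocyclohexyl]-6-methylhepta-1,5-dien-3-yl (2Z)-2-methylbut-2-enoate | C=C([C@H]1[C@H](O[Si](C)(C)C(C)(C)C)[C@@H]([N+](=O)[O-])[C@H](C)[C@H](O)[C@@H]1OC(C)=O)[C@H](CC=C(C)C)OC(=O)/C(C)=C\C | intermediate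
19 | nitro ketone, (3S)-2-[(1R,2S,3S,4S,6R)-6-(acetyloxy)-2-{[tert-butyl(dimethyl)silyl]oxy}-4-methyl-3-nitro-5-oxocyclohexyl]-6-methylhepta-1,5-dien-3-yl (2Z)-2-methylbut-2-enoate | C=C([C@H]1[C@H](O[Si](C)(C)C(C)(C)C)[C@@H]([N+](=O)[O-])[C@H](C)C(=O)[C@@H]1OC(C)=O)[C@H](CC=C(C)C)OC(=O)/C(C)=C\C | intermediate
20 | (3S)-2-[(1R,2R,6R)-6-(acetyloxy)-2-{[tert-butyl(dimethyl)silyl]oxy}-4-methyl-5-oxocyclohex-3-en-1-yl]-6-methylhepta-1,5-dien-3-yl (2Z)-2-methylbut-2-enoate | C=C([C@H]1[C@H](O[Si](C)(C)C(C)(C)C)C=C(C)C(=O)[C@@H]1OC(C)=O)[C@H](CC=C(C)C)OC(=O)/C(C)=C\C | intermediate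
21 | (3S)-2-[(1R,2S,3R,4R,6R)-4-(acetyloxy)-2-{[tert-butyl(dimethyl)silyl]oxy}-6-methyl-5-oxo-7-oxabicyclo[4.1.0]heptan-3-yl]-6-methylhepta-1,5-dien-3-yl (2Z)-2-methylbut-2-enoate | C=C([C@H]1[C@H](O[Si](C)(C)C(C)(C)C)[C@H]2O[C@@]2(C)C(=O)[C@@H]1OC(C)=O)[C@H](CC=C(C)C)OC(=O)/C(C)=C\C | intermediate
22 | (3S)-2-[(1R,2S,3S,4R,6R)-4-(acetyloxy)-2-hydroxy-6-methyl-5-oxo-7-oxabicyclo[4.1.0]heptan-3-yl]-6-methylhepta-1,5-dien-3-yl (2Z)-2-methylbut-2-enoate | C=C([C@H]1[C@H](O)[C@H]2O[C@@]2(C)C(=O)[C@@H]1OC(C)=O)[C@H](CC=C(C)C)OC(=O)/C(C)=C\C | target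

Total step count: 12. Longest linear sequence: 11 steps (steps 2 to 12, from 4).

Steps most likely to fail

Step 6 (proposed new method). The dienamine may attack through its γ-carbon or condense with itself. The β,γ-unsaturated aldol adduct may drift into conjugation or dehydrate before the ring closes. The side-chain carbinol centre may erode through the alternative dienamine. Equilibration to the all-trans C3/C4/C5 array may stay incomplete. The fallback makes the same two bonds in separate, known operations; it sets out from 3 (with 11) and returns at 13. The aldehyde of 3 is masked as the dimethyl acetal F1 (MeOH, PPTS). The nitronate of F1 (tetramethylguanidine, THF) adds to the aldehyde of 11 in an intermolecular Henry reaction to give the open-chain nitro alcohol F2, which carries the C5–C6 bond. Wet acid (Amberlyst-15, acetone/H2O) frees the aldehyde F3. Me2AlCl (CH2Cl2, −78 °C) then closes C3–C4 by an intramolecular carbonyl-ene cyclisation of the citronellal-to-isopulegol kind. The transferred hydrogen comes from the allylic methyl, so the exocyclic methylene appears, and the chair transition state places the new hydroxyl and the side chain equatorial. A short Et3N equilibration of the carbinol and nitro-bearing centres gives 13.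

Step 11. Facial selectivity may be poor, because the C4 side chain sits 1,3 to the attacked carbon and opposes the C5 silyloxy group. The basic peroxide may also cleave the α-acetoxy group. The fallback is a hydroxyl-directed epoxidation; it sets out from 20 and returns at 21. Luche reduction (NaBH4, CeCl3·7H2O, MeOH, −78 °C) should give the pseudo-equatorial C2 allylic alcohol F4, trans to the C3 acetate. VO(acac)2 with t-BuOOH (CH2Cl2, 0 °C) should deliver the oxirane syn to that hydroxyl, which is also anti to the C5 silyloxy group, giving epoxy alcohol F5. Dess–Martin oxidation restores the ketone and gives 21.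

Step 8. Boronate formation may be incomplete, or the boronate may exchange during silylation, so that C2 or C3 is silylated or the product is silylated twice. The fallback uses an isolable ketal in place of the transient boronate; it sets out from 14 and returns at 17. The cis C2/C3 diol is tied up as the acetonide F6 (2,2-dimethoxypropane, PPTS, acetone). The remaining C5 hydroxyl is silylated to the silylated acetonide F7 (TBSOTf, 2,6-lutidine, CH2Cl2, −78 °C). Aqueous acetic acid (THF, rt) removes the acetonide and gives 17.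

Further compounds
F1 | step 6 | dimethyl acetal of 3, (2S,3S)-2-[(tert-butyldimethylsilyl)oxy]-1,1-dimethoxy-3-methyl-4-nitrobutane | COC(OC)[C@@H](O[Si](C)(C)C(C)(C)C)[C@@H](C)C[N+](=O)[O-]
F2 | step 6 | open-chain nitro alcohol, (2S,3S,4S,5S,6E,8S)-2-[(tert-butyldimethylsilyl)oxy]-5-hydroxy-1,1-dimethoxy-3,7,11-trimethyl-4-nitrododeca-6,10-dien-8-yl (2Z)-2-methylbut-2-enoate (drawn as the C4/C5 isomer that maps onto 13) | COC(OC)[C@@H](O[Si](C)(C)C(C)(C)C)[C@@H](C)[C@H]([N+](=O)[O-])[C@@H](O)/C=C(\C)[C@H](CC=C(C)C)OC(=O)/C(C)=C\C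
F3 | step 6 | aldehyde from F2, (2S,3S,4S,5S,6E,8S)-2-[(tert-butyldimethylsilyl)oxy]-5-hydroxy-3,7,11-trimethyl-4-nitro-1-oxododeca-6,10-dien-8-yl (2Z)-2-methylbut-2-enoate | O=C[C@@H](O[Si](C)(C)C(C)(C)C)[C@@H](C)[C@H]([N+](=O)[O-])[C@@H](O)/C=C(\C)[C@H](CC=C(C)C)OC(=O)/C(C)=C\C
F4 | step 11 | C2 allylic alcohol from 20 (C2 hydroxyl trans to the C3 acetate, other centres as in 20) | C=C([C@H]1[C@H](O[Si](C)(C)C(C)(C)C)C=C(C)[C@@H](O)[C@@H]1OC(C)=O)[C@H](CC=C(C)C)OC(=O)/C(C)=C\C
F5 | step 11 | epoxy alcohol from F4 (C1–C6 oxirane on the face of the C2 hydroxyl, trans to the C5 silyloxy group) | C=C([C@H]1[C@H](O[Si](C)(C)C(C)(C)C)[C@H]2O[C@@]2(C)[C@@H](O)[C@@H]1OC(C)=O)[C@H](CC=C(C)C)OC(=O)/C(C)=C\C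
F6 | step 8 | acetonide of 14 across the cis C2 and C3 oxygens (C5 hydroxyl free, configuration as in 14) | C=C([C@H]1[C@H](O)[C@@H]([N+](=O)[O-])[C@H](C)[C@@H]3OC(C)(C)O[C@H]13)[C@H](CC=C(C)C)OC(=O)/C(C)=C\C
F7 | step 8 | C5 tert-butyldimethylsilyl ether of acetonide F6 | C=C([C@H]1[C@H](O[Si](C)(C)C(C)(C)C)[C@@H]([N+](=O)[O-])[C@H](C)[C@@H]3OC(C)(C)O[C@H]13)[C@H](CC=C(C)C)OC(=O)/C(C)=C\C
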